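Per hour is the unit for these flasks. Dusk and noon share one recipe, are stopped at 12 h and 25 h, and hold an amount of added ligand between those of the runs elm and oak.

| flask | substrate | gas | free catalyst | added ligand | remark | time |
|---|---|---|---|---|---|---|
| elm | 0.010 M | 4.2 mM (held) | 3.3 mol% | 0.25 mM | run made earlier |  |
| oak | 0.010 M | 4.2 mM (held) | 3.3 mol% | 0.55 mM | run made earlier |  |
| dusk | 0.010 M | 4.2 mM (held) | 3.3 mol% | 0.37 mM |  | 12 h |
| noon | 0.010 M | 4.2 mM (held) | 3.3 mol% | 0.37 mM |  | 25 h |

| run | time / h | target / % | substrate / % | catalyst intermediate C / % | over-reaction product / % |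
|---|---|---|---|---|---|
| elm | 1.00 | 19 | 52 | 1 | 30 |
| elm | 3.00 | 6 | 7 | 0 | 85 |
| elm | 5.00 | 1 | 0 | 1 | 96 |
| elm | 8.00 | 0 | 0 | 1 | 100 |
| elm | 12.0 | 0 | 0 | 0 | 98 |
| elm | 15.0 | 2 | 0 | 0 | 102 |
| oak | 2.50 | 8 | 24 | 2 | 68 |
| oak | 5.00 | 1 | 4 | 2 | 95 |
| oak | 8.00 | 0 | 2 | 0 | 99 |
| oak | 10.0 | 1 | 2 | 0 | 100 |
| oak | 12.0 | 2 | 0 | 0 | 102 |
| oak | 15.0 | 2 | 0 | 0 | 98 |

(standard deviation of a reading: 1.5 percentage points)

- which of these there is most of at the end, counted by the substrate in it, dusk (substrate / target / catalyst intermediate C / over-reaction product)
- which of these there is most of at the end, counted by the substrate in it, noon (substrate / target / catalyst intermediate C / over-reaction product)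
- the largest of these amounts at the end, in percent of the substrate charged, dusk
- the largest of these amounts at the end, in percent of the substrate charged, noon

With the gas held, the fall of c(substrate) can be treated as pseudo-first-order, a loss of a fixed fraction per hour at rate constant k. Integrated, c(substrate) is its charge times exp(−kt), so one reading gives k as the logarithm of charge over reading, divided by the time. Elm's reading at 1.00 h gives 0.654 h⁻¹. Oak's at 2.50 h gives 0.571 h⁻¹, which is slower and is kept as the cautious reading. Falling to a fiftieth of the charge then takes 6.85 h. This clearing time is the quantity carried on.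

The bench rule says that a setting between two finished runs finishes too. By this reckoning, dusk has 1.75 clearing times and noon 3.65. The rule is at its border where added ligand passes the catalyst charged. That ratio is 0.758 in elm, 1.12 in dusk and noon, and 1.67 in oak, so it crosses one inside the bracket. But oak, beyond the crossing, still cleared, with 98 % over-reaction product at its last reading. The reckoning therefore stands.

The forecast agrees, with over-reaction product at 100 % for dusk and over-reaction product at 100 % for noon, since “the bracketing runs show no steep titration behaviour”.

The simulation gives over-reaction product at >99.9 % for dusk and over-reaction product at 100 % for noon, as forecast.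

    substrate + free catalyst → catalyst intermediate A (k = 1.50 M⁻¹ s⁻¹)
    coupling partner + catalyst intermediate A → catalyst intermediate B (k = 19.0 M⁻¹ s⁻¹)
    catalyst intermediate B → catalyst intermediate C (k = 1.30 s⁻¹)
    catalyst intermediate C → free catalyst + target (k = 0.00860 s⁻¹)
    free catalyst + added ligand ⇌ idle complex (K = 3900 M⁻¹, k = 1.30 M⁻¹ s⁻¹)
    target → over-reaction product (k = 6.50 × 10⁻⁴ s⁻¹)
    gas ⇌ coupling partner, rate k7*(csat - [coupling partner]) (kL = 0.0120 s⁻¹)

Noon's substrate passes the mark of the clearing time by 5.03 h, earlier than the clearing time and before the stop of dusk at 12 h. The target's half-life by its step to over-reaction product, 0.30 h, is shorter than the 1.15 h by which half of the substrate's first step is done in noon, and stopping later changes nothing.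

For the neighbour, noon with 5.6 mol% of free catalyst, k taken in proportion to the loading shortens the clearing time to 4.04 h, well inside 25 h. The computed flask ends with 100 % over-reaction product and 0 % substrate.

The data were computed for an exercise; scatter was added.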